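**Retrosynthetic overview**
1. Endgame: removal of three aryl benzyl ethers and one diol acetonide; the C3–CH2(ring A) bond comes from trans-selective alkylation of a 4-substituted butanolide with a vanillyl bromide.
2. Butanolide ring: the C3–C4 bond is closed by a catalyst-controlled intramolecular carbene C–H insertion of a 3-arylpropyl diazoacetate, which also creates the C4 stereocenter.
3. Enabling feature: lactone C4 is a methine flanked by the ring OCH2 (C5) and the benzylic CH2 of ring B, and C3 lies between C4 and the carbonyl. Unfolded, O1–C5–C4–CH2–ring B is a 3-arylpropyl ester whose central CH2 sits 1,5 to a carbene at C3.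
4. Side chain (1R,2R diol, aryl and benzylic OH anti): auxiliary-controlled anti-aldol of a ring B arylacetyl imide with O-benzylvanillin, then reduction. Ring B comes from 5-allyl-2-hydroxy-3-methoxybenzaldehyde (CHO → CH2CO, allyl → (CH2)3OH).
5. Ring order: temporary 1,3-dioxane (step 8), then the butanolide (step 12); no other ring is formed.

Key step: step 12

Assumption: aldehyde 1 is taken as a catalogue compound; the target is read as 3R,4R (trans lactone) and 1R,2R in the side chain. Ring A is the aryl of the C3 benzyl group, ring B the central aryl, ring C the aryl on the carbinol carbon.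

**Route**

Step 1
Reactants: 1 5-allyl-2-hydroxy-3-methoxybenzaldehyde
Product: 2 5-allyl-2-(benzyloxy)-3-methoxybenzaldehyde
Conditions: BnBr, K2CO3, DMF, 60 °C
Reagents that add atoms: benzyl bromide BrCc1ccccc1
Why: Williamson etherification of the phenol gives a benzyl ether that should survive bases, hydrides and the carbene step and leaves by hydrogenolysis at the end.

Step 2
Reactants: 2 5-allyl-2-(benzyloxy)-3-methoxybenzaldehyde
Product: 3 1-allyl-4-(benzyloxy)-3-methoxy-5-(2-methoxyvinyl)benzene (E/Z mixture)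
Conditions: Ph3P(CH2OMe)Cl, KN(SiMe3)2, THF, 0 °C to rt
Reagents that add atoms: (methoxymethyl)triphenylphosphonium chloride COC[P+](c1ccccc1)(c1ccccc1)c1ccccc1.[Cl-]
Why: Wittig methoxymethylenation adds the one carbon needed for the arylacetic unit; the ylide is preformed with one equivalent of base so that the allyl group should not isomerize.

Step 3
Reactants: 3 1-allyl-4-(benzyloxy)-3-methoxy-5-(2-methoxyvinyl)benzene
Product: 4 2-[5-allyl-2-(benzyloxy)-3-methoxyphenyl]acetaldehyde
Conditions: 2 M aq. HCl, THF, 40 °C; crude product used at once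
Reagents that add atoms: water O
Why: Acid hydrolysis of the enol ether (C-protonation, hemiacetal, loss of methanol) should give the arylacetaldehyde without touching the allyl group or the benzyl ether.

Step 4
Reactants: 4 2-[5-allyl-2-(benzyloxy)-3-methoxyphenyl]acetaldehyde
Product: 5 2-[5-allyl-2-(benzyloxy)-3-methoxyphenyl]acetic acid
Conditions: NaClO2, NaH2PO4, 2-methyl-2-butene, t-BuOH/H2O, rt
Reagents that add atoms: sodium chlorite [Na+].[O-]Cl=O
Why: Pinnick oxidation is selective for the aldehyde, and the alkene scavenger should keep hypochlorous acid away from the allyl group and the electron-rich ring.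

Step 5
Reactants: 5 2-[5-allyl-2-(benzyloxy)-3-methoxyphenyl]acetic acid; 6 (R)-4-benzyloxazolidin-2-one
Product: 8 (R)-3-{2-[5-allyl-2-(benzyloxy)-3-methoxyphenyl]acetyl}-4-benzyloxazolidin-2-one, via mixed pivalic anhydride 7 (not isolated)
Conditions: t-BuCOCl, Et3N, THF, −20 °C; then 6, LiCl, −20 °C to rt
Reagents that add atoms: none
Why: N-acylation of the oxazolidinone through the mixed anhydride under LiCl/Et3N activation is a standard way to attach this auxiliary to an arylacetic acid.

Step 6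
Reactants: 8 (R)-3-{2-[5-allyl-2-(benzyloxy)-3-methoxyphenyl]acetyl}-4-benzyloxazolidin-2-one; 9 4-(benzyloxy)-3-methoxybenzaldehyde
Product: 10 (R)-3-{(2S,3R)-2-[5-allyl-2-(benzyloxy)-3-methoxyphenyl]-3-[4-(benzyloxy)-3-methoxyphenyl]-3-(trimethylsilyloxy)propanoyl}-4-benzyloxazolidin-2-one
Conditions: MgCl2 (0.2 equiv), Et3N, Me3SiCl, EtOAc, rt
Reagents that add atoms: chlorotrimethylsilane C[Si](C)(C)Cl
Why: In this magnesium-halide-catalyzed direct anti-aldol of an N-acyloxazolidinone, soft enolization gives the chelated Z-enolate, the aldehyde adds through a boat-like transition state on the face opposite the auxiliary benzyl group, which should set C2 as S and C3 as R (aryl and oxygen anti), and silylation of the aldolate turns the metal over and blocks retro-aldol.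

Step 7
Reactants: 10 the silylated aldol adduct
Product: 12 (1R,2R)-2-[5-allyl-2-(benzyloxy)-3-methoxyphenyl]-1-[4-(benzyloxy)-3-methoxyphenyl]propane-1,3-diol, via silyl ether alcohol 11 (not isolated)
Conditions: LiBH4, MeOH (2 equiv), THF, 0 °C; then 1 M aq. citric acid, MeOH, rt
Reagents that add atoms: none
Why: Reductive cleavage of the imide with LiBH4 should give the primary alcohol without epimerizing the α-aryl center while it is still silylated, and the mild acid work-up removes the trimethylsilyl group and returns the auxiliary.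

Step 8
Reactants: 12 (1R,2R)-2-[5-allyl-2-(benzyloxy)-3-methoxyphenyl]-1-[4-(benzyloxy)-3-methoxyphenyl]propane-1,3-diol
Product: 13 (4R,5R)-5-[5-allyl-2-(benzyloxy)-3-methoxyphenyl]-4-[4-(benzyloxy)-3-methoxyphenyl]-2,2-dimethyl-1,3-dioxane
Conditions: 2,2-dimethoxypropane, PPTS (cat.), CH2Cl2, rt
Reagents that add atoms: 2,2-dimethoxypropane COC(C)(C)OC
Why: Transacetalization masks both hydroxyls as a trans-4,5-disubstituted dioxane, whose diaxial H4–H5 coupling should also confirm the anti relationship.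

Step 9
Reactants: 13 the allyl dioxane
Product: 15 3-{4-(benzyloxy)-3-[(4R,5R)-4-(4-(benzyloxy)-3-methoxyphenyl)-2,2-dimethyl-1,3-dioxan-5-yl]-5-methoxyphenyl}propan-1-ol, via B-alkyl-9-BBN adduct 14 (not isolated)
Conditions: 9-BBN, THF, 0 °C to rt; then NaOH, H2O2, 0 °C
Reagents that add atoms: hydrogen peroxide OO
Why: Anti-Markovnikov hydroboration–oxidation of the terminal alkene with the bulky borane should give only the primary alcohol and leave acetal and benzyl ethers untouched.

Step 10
Reactants: 15 the 3-arylpropanol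
Product: 16 bromoacetate of 15
Conditions: BrCH2COBr, NaHCO3, MeCN, 0 °C
Reagents that add atoms: bromoacetyl bromide BrCC(Br)=O
Why: Acylation of the primary alcohol with the acid bromide under bicarbonate buffering should keep the acetonide intact.

Step 11
Reactants: 16 the bromoacetate
Product: 17 diazoacetate of 15
Conditions: TsNHNHTs, DBU, THF, 0 °C
Reagents that add atoms: N,N'-ditosylhydrazine Cc1ccc(cc1)S(=O)(=O)NNS(=O)(=O)c1ccc(C)cc1
Why: N-alkylation of ditosylhydrazine by the bromoacetate followed by two base-induced losses of sulfinate is a mild, established route to diazoacetates of functionalized alcohols.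

Step 12
Reactants: 17 the diazoacetate
Product: 18 (R)-4-{4-(benzyloxy)-3-[(4R,5R)-4-(4-(benzyloxy)-3-methoxyphenyl)-2,2-dimethyl-1,3-dioxan-5-yl]-5-methoxybenzyl}dihydrofuran-2(3H)-one
Conditions: Rh2(4R-MPPIM)4 (1 mol %; MPPIM = methyl 2-oxo-1-(3-phenylpropanoyl)imidazolidine-4-carboxylate), CH2Cl2, reflux, 17 added by syringe pump over 10 h to about 0.02 M
Reagents that add atoms: none
Why: Loss of N2 from 17 at the divalent rhodium center gives an electrophilic rhodium carbene whose carbon (future C3) inserts, through a concerted asynchronous three-center transition state, into one C–H bond of the central methylene of the 3-arylpropyl chain (future C4), which makes the C3–C4 bond and releases the catalyst. The closest known reaction type is the enantioselective C–H insertion of 3-arylpropyl diazoacetates to 4-benzylbutanolides with chiral dirhodium carboxamidates. The butanolide closes in the 1,5 mode (carbene carbon, C=O, O, OCH2, CH2; five-membered transition state), and with carboxamidate ligands the six-membered alternative at the benzylic CH2 and the four-membered one at OCH2 should not compete. The new stereocenter C4 is set by the catalyst alone, whose four ester arms around the carbene discriminate the two diastereotopic hydrogens; the 4R catalyst is chosen as the antipode expected to give (4R)-18, a sense to be confirmed on a simple 3-arylpropyl model since the 4S antipode would give the C4 epimer. The step needs chemoselectivity for insertion over addition to the electron-rich ring B, carbene dimerization and attack on ether oxygens or on the activated C–H bonds of the dioxane and benzyl ethers. This is secured by the weakly electrophilic carboxamidate carbene, by slow addition at high dilution, and by the meta position of the dioxane on ring B, which puts those sites out of reach of a small-ring transition state.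

Step 13
Reactants: 19 [4-(benzyloxy)-3-methoxyphenyl]methanol
Product: 20 1-(benzyloxy)-4-(bromomethyl)-2-methoxybenzene
Conditions: PBr3, Et2O, 0 °C; used fresh
Reagents that add atoms: phosphorus tribromide BrP(Br)Br
Why: Bromide displacement of the activated phosphite ester gives the electron-rich benzyl bromide, which is made just before use because it does not store well.

Step 14
Reactants: 18 the 4-substituted butanolide; 20 1-(benzyloxy)-4-(bromomethyl)-2-methoxybenzene
Product: 22 (3R,4R)-3-[4-(benzyloxy)-3-methoxybenzyl]-4-{4-(benzyloxy)-3-[(4R,5R)-4-(4-(benzyloxy)-3-methoxyphenyl)-2,2-dimethyl-1,3-dioxan-5-yl]-5-methoxybenzyl}dihydrofuran-2(3H)-one, via lithium enolate 21 (not isolated)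
Conditions: LiN(SiMe3)2, THF, −78 °C; then 20, DMPU, −78 to −30 °C
Reagents that add atoms: none
Why: In this lactone enolate alkylation the benzyl bromide approaches the planar enolate anti to the C4 substituent, so C3 should be set trans to C4 (3R) by substrate control.

Step 15
Reactants: 22 the protected dibenzylbutanolide
Product: 23 (3R,4R)-3-[4-(benzyloxy)-3-methoxybenzyl]-4-{4-(benzyloxy)-3-[(1R,2R)-1-(4-(benzyloxy)-3-methoxyphenyl)-1,3-dihydroxypropan-2-yl]-5-methoxybenzyl}dihydrofuran-2(3H)-one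
Conditions: AcOH/THF/H2O (3:1:1), 40 °C
Reagents that add atoms: none
Why: Mild aqueous acid hydrolyzes the acetonide at the acetal carbon and should be too weak to ionize the benzylic C–O bond or to open the lactone.

Step 16
Reactants: 23 the tri-O-benzyl diol
Product: 24 (3R,4R)-3-(4-hydroxy-3-methoxybenzyl)-4-{4-hydroxy-3-[(1R,2R)-1,3-dihydroxy-1-(4-hydroxy-3-methoxyphenyl)propan-2-yl]-5-methoxybenzyl}dihydrofuran-2(3H)-one (target)
Conditions: H2 (1 atm), 10 % Pd/C, EtOAc/EtOH, rt, stopped at full conversion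
Reagents that add atoms: none
Why: Hydrogenolysis of aryl benzyl ethers under neutral conditions at 1 atm is much faster than loss of a secondary benzylic hydroxyl, so the three phenols should be freed with the diol, lactone and all four stereocenters intact.

**Compound list**
1 | 5-allyl-2-hydroxy-3-methoxybenzaldehyde | C=CCc1cc(OC)c(O)c(C=O)c1 | starting material
2 | 5-allyl-2-(benzyloxy)-3-methoxybenzaldehyde | C=CCc1cc(OC)c(OCc2ccccc2)c(C=O)c1 | intermediate
3 | 1-allyl-4-(benzyloxy)-3-methoxy-5-(2-methoxyvinyl)benzene (E/Z mixture) | C=CCc1cc(OC)c(OCc2ccccc2)c(C=COC)c1 | intermediate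
4 | 2-[5-allyl-2-(benzyloxy)-3-methoxyphenyl]acetaldehyde | C=CCc1cc(OC)c(OCc2ccccc2)c(CC=O)c1 | intermediate
5 | 2-[5-allyl-2-(benzyloxy)-3-methoxyphenyl]acetic acid | C=CCc1cc(OC)c(OCc2ccccc2)c(CC(=O)O)c1 | intermediate
6 | (R)-4-benzyloxazolidin-2-one | O=C1N[C@H](Cc2ccccc2)CO1 | starting material
7 | mixed anhydride of 5 with pivalic acid | C=CCc1cc(OC)c(OCc2ccccc2)c(CC(=O)OC(=O)C(C)(C)C)c1 | intermediate
8 | (R)-3-{2-[5-allyl-2-(benzyloxy)-3-methoxyphenyl]acetyl}-4-benzyloxazolidin-2-one | C=CCc1cc(OC)c(OCc2ccccc2)c(CC(=O)N2[C@H](Cc3ccccc3)COC2=O)c1 | intermediate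
9 | 4-(benzyloxy)-3-methoxybenzaldehyde | COc1cc(C=O)ccc1OCc1ccccc1 | starting material
10 | (R)-3-{(2S,3R)-2-[5-allyl-2-(benzyloxy)-3-methoxyphenyl]-3-[4-(benzyloxy)-3-methoxyphenyl]-3-(trimethylsilyloxy)propanoyl}-4-benzyloxazolidin-2-one | C=CCc1cc(OC)c(OCc2ccccc2)c(c1)[C@H](C(=O)N1[C@H](Cc2ccccc2)COC1=O)[C@@H](O[Si](C)(C)C)c1ccc(OCc2ccccc2)c(OC)c1 | intermediate
11 | (2R,3R)-2-[5-allyl-2-(benzyloxy)-3-methoxyphenyl]-3-[4-(benzyloxy)-3-methoxyphenyl]-3-(trimethylsilyloxy)propan-1-ol | C=CCc1cc(OC)c(OCc2ccccc2)c(c1)[C@H](CO)[C@@H](O[Si](C)(C)C)c1ccc(OCc2ccccc2)c(OC)c1 | intermediate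
12 | (1R,2R)-2-[5-allyl-2-(benzyloxy)-3-methoxyphenyl]-1-[4-(benzyloxy)-3-methoxyphenyl]propane-1,3-diol | C=CCc1cc(OC)c(OCc2ccccc2)c(c1)[C@H](CO)[C@@H](O)c1ccc(OCc2ccccc2)c(OC)c1 | intermediate
13 | (4R,5R)-5-[5-allyl-2-(benzyloxy)-3-methoxyphenyl]-4-[4-(benzyloxy)-3-methoxyphenyl]-2,2-dimethyl-1,3-dioxane | C=CCc1cc(OC)c(OCc2ccccc2)c(c1)[C@@H]1COC(C)(C)O[C@H]1c1ccc(OCc2ccccc2)c(OC)c1 | intermediate
14 | B-alkyl-9-borabicyclo[3.3.1]nonane adduct of 13 | C(CCc1cc(OC)c(OCc2ccccc2)c(c1)[C@@H]1COC(C)(C)O[C@H]1c1ccc(OCc2ccccc2)c(OC)c1)B1C2CCCC1CCC2 | intermediate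
15 | 3-{4-(benzyloxy)-3-[(4R,5R)-4-(4-(benzyloxy)-3-methoxyphenyl)-2,2-dimethyl-1,3-dioxan-5-yl]-5-methoxyphenyl}propan-1-ol | OCCCc1cc(OC)c(OCc2ccccc2)c(c1)[C@@H]1COC(C)(C)O[C@H]1c1ccc(OCc2ccccc2)c(OC)c1 | intermediate
16 | bromoacetate of 15 | BrCC(=O)OCCCc1cc(OC)c(OCc2ccccc2)c(c1)[C@@H]1COC(C)(C)O[C@H]1c1ccc(OCc2ccccc2)c(OC)c1 | intermediate
17 | diazoacetate of 15 | [N-]=[N+]=CC(=O)OCCCc1cc(OC)c(OCc2ccccc2)c(c1)[C@@H]1COC(C)(C)O[C@H]1c1ccc(OCc2ccccc2)c(OC)c1 | intermediate
18 | (R)-4-{4-(benzyloxy)-3-[(4R,5R)-4-(4-(benzyloxy)-3-methoxyphenyl)-2,2-dimethyl-1,3-dioxan-5-yl]-5-methoxybenzyl}dihydrofuran-2(3H)-one | O=C1C[C@@H](Cc2cc(OC)c(OCc3ccccc3)c(c2)[C@@H]2COC(C)(C)O[C@H]2c2ccc(OCc3ccccc3)c(OC)c2)CO1 | intermediate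
19 | [4-(benzyloxy)-3-methoxyphenyl]methanol | COc1cc(CO)ccc1OCc1ccccc1 | starting material
20 | 1-(benzyloxy)-4-(bromomethyl)-2-methoxybenzene | COc1cc(CBr)ccc1OCc1ccccc1 | intermediate
21 | lithium enolate of 18 | [Li]OC1=C[C@@H](Cc2cc(OC)c(OCc3ccccc3)c(c2)[C@@H]2COC(C)(C)O[C@H]2c2ccc(OCc3ccccc3)c(OC)c2)CO1 | intermediate
22 | (3R,4R)-3-[4-(benzyloxy)-3-methoxybenzyl]-4-{4-(benzyloxy)-3-[(4R,5R)-4-(4-(benzyloxy)-3-methoxyphenyl)-2,2-dimethyl-1,3-dioxan-5-yl]-5-methoxybenzyl}dihydrofuran-2(3H)-one | COc1cc(C[C@H]2C(=O)OC[C@@H]2Cc2cc(OC)c(OCc3ccccc3)c(c2)[C@@H]2COC(C)(C)O[C@H]2c2ccc(OCc3ccccc3)c(OC)c2)ccc1OCc1ccccc1 | intermediate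
23 | (3R,4R)-3-[4-(benzyloxy)-3-methoxybenzyl]-4-{4-(benzyloxy)-3-[(1R,2R)-1-(4-(benzyloxy)-3-methoxyphenyl)-1,3-dihydroxypropan-2-yl]-5-methoxybenzyl}dihydrofuran-2(3H)-one | COc1cc(C[C@H]2C(=O)OC[C@@H]2Cc2cc(OC)c(OCc3ccccc3)c(c2)[C@H](CO)[C@@H](O)c2ccc(OCc3ccccc3)c(OC)c2)ccc1OCc1ccccc1 | intermediate
24 | (3R,4R)-3-(4-hydroxy-3-methoxybenzyl)-4-{4-hydroxy-3-[(1R,2R)-1,3-dihydroxy-1-(4-hydroxy-3-methoxyphenyl)propan-2-yl]-5-methoxybenzyl}dihydrofuran-2(3H)-one | COc1cc(C[C@H]2C(=O)OC[C@@H]2Cc2cc(OC)c(O)c([C@H](CO)[C@@H](O)c3ccc(O)c(OC)c3)c2)ccc1O | target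

**Step count**
Total: 16 steps. Longest linear sequence: 15 steps (1–12, then 14–16); step 13 is a one-step side branch.

**Steps most likely to fail, with fallbacks**

Step 12. The carbene may dimerize, add to the electron-rich ring B, or discriminate the two diastereotopic C–H bonds poorly on this large substrate. The fallback makes the C3–C4 bond by auxiliary-controlled alkylation and closes the ring by lactonization. It sets out from alcohol 15. Oxidation (TEMPO, NaOCl cat., NaClO2, MeCN/phosphate buffer pH 6.7) would give the 3-arylpropanoic acid F1. Acylation of (S)-4-benzyloxazolidin-2-one (t-BuCOCl, Et3N, LiCl, THF) would give the imide F2. Enolization with NaN(SiMe3)2 in THF at −78 °C and alkylation with tert-butyl bromoacetate would give the alkylated imide F3, with the new center R because the electrophile enters anti to the auxiliary benzyl group on the chelated Z-enolate. LiBH4/MeOH in THF at 0 °C would give the hydroxy ester F4, and NaH (cat.) in THF would close it to lactone 18, where the route is rejoined.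

Step 6. The hindered ortho-substituted arylacetyl imide may give low anti or facial selectivity, or the adduct may erode by retro-aldol. The fallback uses no auxiliary: relative configuration comes from a magnesium enediolate and absolute configuration from resolution. It sets out from acid 5. Double deprotonation with i-PrMgCl (2.1 equiv) in THF at 0 °C and addition of aldehyde 9 (Ivanov reaction, chair transition state) would give the racemic anti hydroxy acid F5. Preparative chromatography on a chiral stationary phase would give the (2S,3R)-hydroxy acid F6. LiAlH4 in THF at 0 °C would reduce F6 to diol 12, where the route is rejoined.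

Step 16. Once the para-phenol of ring C is free, the benzylic hydroxyl may be lost by hydrogenolysis, or debenzylation may stall. The fallback masks the benzylic oxygen during hydrogenolysis. It sets out from diol 23. TBSOTf and 2,6-lutidine in CH2Cl2 would give the bis-silyl ether F7. H2 over Pd/C in EtOAc would give the triphenol F8, with the benzylic C–O bond shielded by the bulky silyl group. HF·pyridine in THF at 0 °C would then give target 24.

**Further compounds**
F1 | step 12 | 3-{4-(benzyloxy)-3-[(4R,5R)-4-(4-(benzyloxy)-3-methoxyphenyl)-2,2-dimethyl-1,3-dioxan-5-yl]-5-methoxyphenyl}propanoic acid | OC(=O)CCc1cc(OC)c(OCc2ccccc2)c(c1)[C@@H]1COC(C)(C)O[C@H]1c1ccc(OCc2ccccc2)c(OC)c1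
F2 | step 12 | (S)-4-benzyl-3-(3-arylpropanoyl)oxazolidin-2-one from F1 | O=C(CCc1cc(OC)c(OCc2ccccc2)c(c1)[C@@H]1COC(C)(C)O[C@H]1c1ccc(OCc2ccccc2)c(OC)c1)N1[C@@H](Cc2ccccc2)COC1=O
F3 | step 12 | tert-butyl (R)-3-(arylmethyl)-4-[(S)-4-benzyl-2-oxooxazolidin-3-yl]-4-oxobutanoate | O=C([C@@H](CC(=O)OC(C)(C)C)Cc1cc(OC)c(OCc2ccccc2)c(c1)[C@@H]1COC(C)(C)O[C@H]1c1ccc(OCc2ccccc2)c(OC)c1)N1[C@@H](Cc2ccccc2)COC1=O
F4 | step 12 | tert-butyl (R)-3-(arylmethyl)-4-hydroxybutanoate | OC[C@@H](CC(=O)OC(C)(C)C)Cc1cc(OC)c(OCc2ccccc2)c(c1)[C@@H]1COC(C)(C)O[C@H]1c1ccc(OCc2ccccc2)c(OC)c1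
F5 | step 6 | racemic anti-2-[5-allyl-2-(benzyloxy)-3-methoxyphenyl]-3-[4-(benzyloxy)-3-methoxyphenyl]-3-hydroxypropanoic acid (2S,3R plus 2R,3S) | C=CCc1cc(OC)c(OCc2ccccc2)c(c1)[C@H](C(=O)O)[C@@H](O)c1ccc(OCc2ccccc2)c(OC)c1.C=CCc1cc(OC)c(OCc2ccccc2)c(c1)[C@@H](C(=O)O)[C@H](O)c1ccc(OCc2ccccc2)c(OC)c1
F6 | step 6 | (2S,3R)-2-[5-allyl-2-(benzyloxy)-3-methoxyphenyl]-3-[4-(benzyloxy)-3-methoxyphenyl]-3-hydroxypropanoic acid | C=CCc1cc(OC)c(OCc2ccccc2)c(c1)[C@H](C(=O)O)[C@@H](O)c1ccc(OCc2ccccc2)c(OC)c1
F7 | step 16 | bis(tert-butyldimethylsilyl) ether of 23 | COc1cc(C[C@H]2C(=O)OC[C@@H]2Cc2cc(OC)c(OCc3ccccc3)c(c2)[C@H](CO[Si](C)(C)C(C)(C)C)[C@@H](O[Si](C)(C)C(C)(C)C)c2ccc(OCc3ccccc3)c(OC)c2)ccc1OCc1ccccc1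
F8 | step 16 | bis(tert-butyldimethylsilyl) ether of 24 | COc1cc(C[C@H]2C(=O)OC[C@@H]2Cc2cc(OC)c(O)c(c2)[C@H](CO[Si](C)(C)C(C)(C)C)[C@@H](O[Si](C)(C)C(C)(C)C)c2ccc(O)c(OC)c2)ccc1O
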